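The synthesis rests on reading the trans-2-aryl-2,3-dihydrobenzofuran of the target (ring oxygen, Cd = O–CH–aryl, Cb = neighbouring CH, resorcinol ring A) as a (2S)-flavanone whose ring A has slipped from C4 to C3. Oxidation of the flavanone enol ether by trivalent iodine triggers exactly this 1,2-aryl shift. In one operation the Cb–ring A bond forms, the pyranone shrinks to the dihydrofuran, the Cd configuration is passed on to Cb, and C4 is pushed out as a methyl ester that later leaves in exchange for ring B. The precursor is (2S)-5-benzyloxy-7-methoxy-2-[4-(tosyloxy)phenyl]chroman-4-one. Friedel–Crafts closure of the seven-membered ring and a Heck union complete the skeleton.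

Key step: step 5

Remarks
- **Labels.** Ca is the CH bonded to ring A and to ring S, the phenol ring of the stilbene. Cc is the CH bonded to ring B and to a 4-hydroxyphenyl group. The seven-membered ring runs Ca–A–A–Cb–B–B–Cc.
- **Configuration check.** The target SMILES reads Cd S, Cb S, Ca R, Cc S, with Cd/Cb trans and Ca/Cc trans. Cd S corresponds to a 2S flavanone because the ranking O > aryl > ring carbon > H is the same in both.
- **Design of the precursor.** The 4'-oxygen is carried as a tosylate instead of an alkyl ether. An electron-rich 2-aryl group would compete as the migrating group (isoflavone pathway) and would help ionise the C2–O bond, which causes racemisation. The same tosylate later shields the Cd–O bond during the Lewis-acid steps 15 and 16. The 5-benzyloxy and 7-methoxy donors stay on ring A, where they raise its migratory aptitude.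
- **Protecting groups.** Methyl ethers are cleaved on the two robust halves, before the acid-sensitive stilbene exists. The union and the last step run on acetates.
- **Assumption.** The antipode of the diene ligand Ph-bod* (2,5-diphenylbicyclo[2.2.2]octa-2,5-diene) needed in steps 4 and 12 is assigned by analogy with cyclic enones and is confirmed on a small scale. Both antipodes are accessible.

Step 1
Reactants: 1 1-(2,6-dihydroxy-4-methoxyphenyl)ethan-1-one
Product: 2 1-[2-(benzyloxy)-6-hydroxy-4-methoxyphenyl]ethan-1-one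
Conditions: BnBr (1.05 equiv), K2CO3, acetone, reflux
Reagents that add atoms: benzyl bromide, BrCc1ccccc1
Why: Williamson etherification should stop at the mono-ether because after the first alkylation the remaining phenol is tied up in a hydrogen bond to the ketone, and this free phenol is the one needed for chromone closure.

Step 2
Reactants: 2 1-[2-(benzyloxy)-6-hydroxy-4-methoxyphenyl]ethan-1-one
Product: 4 5-(benzyloxy)-7-methoxy-4H-chromen-4-one, via enaminone 3 (not isolated)
Conditions: Me2NCH(OMe)2, toluene, 100 °C; concentrate; then conc. HCl, CH2Cl2, 40 °C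
Reagents that add atoms: N,N-dimethylformamide dimethyl acetal, COC(OC)N(C)C
Why: Condensation of the acetyl group with the formamide acetal and acid-induced addition–elimination of the phenol on the enaminone is the standard chromone synthesis from 2-hydroxyacetophenones and tolerates both ethers.

Step 3
Reactants: 5 4-hydroxyphenylboronic acid
Product: 6 4-(tosyloxy)phenylboronic acid
Conditions: TsCl, Na2CO3, THF/H2O, 0 °C to rt; then dilute HCl to pH 3
Reagents that add atoms: 4-toluenesulfonyl chloride, Cc1ccc(cc1)S(Cl)(=O)=O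
Why: Schotten–Baumann sulfonylation of the phenolate is faster than any reaction at boron and installs the electron-poor oxygen substituent that the key step needs on the future Cd aryl group.

Step 4
Reactants: 4 5-(benzyloxy)-7-methoxy-4H-chromen-4-one; 6 4-(tosyloxy)phenylboronic acid
Product: 7 (2S)-5-(benzyloxy)-7-methoxy-2-[4-(tosyloxy)phenyl]chroman-4-one
Conditions: [RhCl(C2H4)2]2 (2.5 mol %), (S,S)-Ph-bod* (5.5 mol %), K3PO4 (0.2 equiv), toluene/H2O 10:1, 40 °C
Reagents that add atoms: none
Why: Hayashi–Miyaura conjugate addition of the aryl–rhodium species to C2 of the chromone sets Cd, the C2-symmetric diene exposing one face of the enone so that the (2S)-flavanone should form in high enantiomeric purity, while the nearly neutral medium and the tosylate disfavour racemisation through opening to the chalcone.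

Step 5
Reactants: 7 (2S)-5-(benzyloxy)-7-methoxy-2-[4-(tosyloxy)phenyl]chroman-4-one
Product: 10 methyl (2S,3S)-4-(benzyloxy)-6-methoxy-2-[4-(tosyloxy)phenyl]-2,3-dihydrobenzofuran-3-carboxylate (trans), via enol ether 8 (not isolated), via iodane ketal 9 (not isolated)
Conditions: HC(OMe)3 (solvent), conc. H2SO4 (0.3 equiv), rt; then PhI(OAc)2 (1.2 equiv), 0 °C to rt
Reagents that add atoms: trimethyl orthoformate, COC(OC)OC
Why: Acid and HC(OMe)3 convert ketone 7 into enol ether 8, PhI(OAc)2 adds its trivalent iodine to C3 from the face opposite the equatorial 2-aryl group while methanol caps C4, and in the resulting ketal 9 the equatorial C3–I bond lies antiperiplanar to the C4–C4a bond, so C4a migrates to C3 as iodobenzene departs and the dimethoxycarbenium ion left at C4 collapses to the methyl ester. The closest known reaction type is the oxidative 1,2-aryl-shift ring contraction of flavanones, and of aryl alkyl ketones in general, with PhI(OAc)2 or Tl(NO3)3 in trimethyl orthoformate. The dihydrofuran is closed by contraction and not by cyclisation of a chain: the C3–C4a bond forms through a bridged phenonium-type transition state at the same time as C4–C4a breaks, which turns the six-membered ring into the five-membered one. C2 (Cd) is a spectator and keeps its S configuration, and the new centre C3 (Cb) is set by anti iodination followed by inversion in the migration, which places the ester trans to the aryl group, the isomer that the epimerisable ester position favours as well. The step needs migration of ring A in preference to migration of the 2-aryl group (isoflavone), to dehydrogenation (flavone) and to attack of the oxidant on ring A. The migrating carbon C4a is ortho, ortho and para to three ether oxygens, whereas the tosylate makes the 2-aryl group a poor migrating group and suppresses ionisation of the C2–O bond, and adding the oxidant only after the enol ether has formed directs it to C3.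

Step 6
Reactants: 10 methyl (2S,3S)-4-(benzyloxy)-6-methoxy-2-[4-(tosyloxy)phenyl]-2,3-dihydrobenzofuran-3-carboxylate
Product: 11 (2S,3S)-4-(benzyloxy)-6-methoxy-2-[4-(tosyloxy)phenyl]-2,3-dihydrobenzofuran-3-carboxylic acid
Conditions: Me3SnOH (6 equiv), ClCH2CH2Cl, 80 °C; then 5% HCl wash
Reagents that add atoms: trimethyltin hydroxide, C[Sn](C)(C)O
Why: Ester cleavage with Me3SnOH works under essentially neutral conditions and so avoids enolate formation at C3, which under hydroxide could expel the C2 aryloxide (retro-oxa-Michael opening) and endanger the tosylate.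

Step 7
Reactants: 11 (2S,3S)-4-(benzyloxy)-6-methoxy-2-[4-(tosyloxy)phenyl]-2,3-dihydrobenzofuran-3-carboxylic acid; 12 1-bromo-3,5-dimethoxybenzene
Product: 13 (2S,3S)-4-(benzyloxy)-3-(3,5-dimethoxyphenyl)-6-methoxy-2-[4-(tosyloxy)phenyl]-2,3-dihydrobenzofuran
Conditions: Ir[dF(CF3)ppy]2(dtbbpy)PF6 (1 mol %), NiCl2·glyme (10 mol %), dtbbpy (15 mol %), Cs2CO3 (1.5 equiv), DMF, blue LEDs, rt
Reagents that add atoms: none
Why: In this metallaphotoredox decarboxylative arylation the photo-oxidised carboxylate loses CO2 to give a planar benzylic C3 radical that is captured by the aryl–nickel species on the face remote from the C2 aryl group, so Cb is re-formed trans with ring B in place of the carboxyl carbon, the aryl tosylate being inert to bipyridine–nickel at room temperature.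

Step 8
Reactants: 13 (2S,3S)-4-(benzyloxy)-3-(3,5-dimethoxyphenyl)-6-methoxy-2-[4-(tosyloxy)phenyl]-2,3-dihydrobenzofuran
Product: 14 (2S,3S)-3-(3,5-dimethoxyphenyl)-6-methoxy-2-[4-(tosyloxy)phenyl]-2,3-dihydrobenzofuran-4-ol
Conditions: H2 (1 atm), 10% Pd/C, EtOAc/EtOH, rt
Reagents that add atoms: none
Why: Catalytic hydrogenolysis removes the only benzyl ether, whereas the methyl ethers, the aryl tosylate and the cyclic benzylic C2–O bond (deactivated by the electron-poor aryl group) should persist.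

Step 9
Reactants: 14 (2S,3S)-3-(3,5-dimethoxyphenyl)-6-methoxy-2-[4-(tosyloxy)phenyl]-2,3-dihydrobenzofuran-4-ol
Product: 15 (2S,3S)-3-(3,5-dimethoxyphenyl)-6-methoxy-2-[4-(tosyloxy)phenyl]-2,3-dihydrobenzofuran-4-yl trifluoromethanesulfonate
Conditions: Tf2O, pyridine, CH2Cl2, 0 °C
Reagents that add atoms: trifluoromethanesulfonic anhydride, O=S(=O)(OS(=O)(=O)C(F)(F)F)C(F)(F)F
Why: O-Sulfonylation of the phenol turns the former flavanone 5-oxygen into a cross-coupling handle at the ring A carbon that will bear Ca.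

Step 10
Reactants: 15 (2S,3S)-3-(3,5-dimethoxyphenyl)-6-methoxy-2-[4-(tosyloxy)phenyl]-2,3-dihydrobenzofuran-4-yl trifluoromethanesulfonate
Product: 16 (2S,3S)-3-(3,5-dimethoxyphenyl)-6-methoxy-2-[4-(tosyloxy)phenyl]-2,3-dihydrobenzofuran-4-carbaldehyde
Conditions: CO (1 atm), Pd(OAc)2 (5 mol %), dppp (5 mol %), Et3SiH, Et3N, DMF, 70 °C
Reagents that add atoms: carbon monoxide, [C-]#[O+]
Why: Palladium-catalysed reductive carbonylation (formylation) of the aryl triflate by oxidative addition, CO insertion and hydride transfer from the silane delivers the carbon that becomes Ca and leaves the far less reactive aryl tosylate untouched.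

Step 11
Reactants: 16 (2S,3S)-3-(3,5-dimethoxyphenyl)-6-methoxy-2-[4-(tosyloxy)phenyl]-2,3-dihydrobenzofuran-4-carbaldehyde
Product: 17 (2S,3S)-3-(3,5-dimethoxyphenyl)-6-methoxy-4-[(E)-2-nitroethenyl]-2-[4-(tosyloxy)phenyl]-2,3-dihydrobenzofuran
Conditions: MeNO2 (solvent), NH4OAc (0.5 equiv), 95 °C
Reagents that add atoms: nitromethane, C[N+](=O)[O-]
Why: Henry condensation with in situ dehydration gives the conjugated (E)-nitroalkene under weakly acidic buffer conditions and adds the carbon that becomes Cc.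

Step 12
Reactants: 17 (2S,3S)-3-(3,5-dimethoxyphenyl)-6-methoxy-4-[(E)-2-nitroethenyl]-2-[4-(tosyloxy)phenyl]-2,3-dihydrobenzofuran; 18 5-bromo-2-methoxyphenylboronic acid
Product: 19 (2S,3S)-4-[(1R)-1-(5-bromo-2-methoxyphenyl)-2-nitroethyl]-3-(3,5-dimethoxyphenyl)-6-methoxy-2-[4-(tosyloxy)phenyl]-2,3-dihydrobenzofuran
Conditions: [RhCl(C2H4)2]2 (3 mol %), Ph-bod* (6.5 mol %, antipode matched to attack anti to ring B), K3PO4 (0.2 equiv), 1,4-dioxane/H2O 10:1, 45 °C
Reagents that add atoms: none
Why: Hayashi–Miyaura conjugate addition to a β-aryl nitroalkene sets Ca as R under ligand control, and the substrate reinforces this sense because in the favoured rotamer (Ca–H turned towards Cb) ring B shields one face of the alkene so that ring S arrives from the opposite face, the aryl bromide being inert to the rhodium catalyst.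

Step 13
Reactants: 19 (2S,3S)-4-[(1R)-1-(5-bromo-2-methoxyphenyl)-2-nitroethyl]-3-(3,5-dimethoxyphenyl)-6-methoxy-2-[4-(tosyloxy)phenyl]-2,3-dihydrobenzofuran
Product: 21 (2R)-2-(5-bromo-2-methoxyphenyl)-2-{(2S,3S)-3-(3,5-dimethoxyphenyl)-6-methoxy-2-[4-(tosyloxy)phenyl]-2,3-dihydrobenzofuran-4-yl}acetaldehyde, via sodium nitronate 20 (not isolated)
Conditions: NaOMe (1.05 equiv), MeOH/THF, 0 °C; then added to TiCl3, NH4OAc, H2O (pH about 6), 0 °C; crude product used at once
Reagents that add atoms: water, O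
Why: In this reductive Nef reaction TiCl3 reduces the nitronate to the imine, which hydrolyses in the cold buffered medium, so that contact of the enolisable diarylacetaldehyde with acid or base is kept short and Ca should be preserved.

Step 14
Reactants: 21 (2R)-2-(5-bromo-2-methoxyphenyl)-2-{(2S,3S)-3-(3,5-dimethoxyphenyl)-6-methoxy-2-[4-(tosyloxy)phenyl]-2,3-dihydrobenzofuran-4-yl}acetaldehyde; 22 4-methoxyphenylmagnesium bromide (THF solution)
Product: 23 (2R)-2-(5-bromo-2-methoxyphenyl)-2-{(2S,3S)-3-(3,5-dimethoxyphenyl)-6-methoxy-2-[4-(tosyloxy)phenyl]-2,3-dihydrobenzofuran-4-yl}-1-(4-methoxyphenyl)ethan-1-ol (both carbinol epimers)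
Conditions: 22 (1.5 equiv), LaCl3·2LiCl (1 equiv), THF, −78 °C; then H2O
Reagents that add atoms: none
Why: Grignard 1,2-addition assisted by the oxophilic, weakly basic lanthanum salt outruns enolisation at −78 °C, spares bromide and tosylate, and the mixture at the carbinol carbon does not matter because this centre is ionised in the next step.

Step 15
Reactants: 23 (2R)-2-(5-bromo-2-methoxyphenyl)-2-{(2S,3S)-3-(3,5-dimethoxyphenyl)-6-methoxy-2-[4-(tosyloxy)phenyl]-2,3-dihydrobenzofuran-4-yl}-1-(4-methoxyphenyl)ethan-1-ol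
Product: 24 core bromide: dihydrobenzofuran-fused dibenzocycloheptane with 5-bromo-2-methoxyphenyl on Ca and 4-methoxyphenyl on Cc and 4-(tosyloxy)phenyl on Cd (OMe on ring A; 2 OMe on ring B; CaR/CcS/CbS/CdS)
Conditions: Bi(OTf)3 (10 mol %), CH2Cl2/(CF3)2CHOH 4:1, −20 °C
Reagents that add atoms: none
Why: Intramolecular dehydrative Friedel–Crafts alkylation, the mode known from the acid-induced cyclisation of 4-styryl-3-aryl-2,3-dihydrobenzofurans, lets the anisyl-stabilised Cc cation be trapped by the ortho carbon of ring B (ortho and para to its methoxy groups) to close the seven-membered ring, and Cc is set as S because the anisyl group takes the position away from the ring B methoxy group and anti to ring S on Ca, while the tosylate keeps the Cd–O bond closed.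

Step 16
Reactants: 24 core bromide (pentamethyl ether, tosylate)
Product: 25 core bromide pentaphenol still carrying the tosylate on the Cd aryl group (CaR/CcS/CbS/CdS)
Conditions: BBr3 (12 equiv), CH2Cl2, −78 °C to rt; then ice/H2O
Reagents that add atoms: none
Why: Lewis-acid ether cleavage with BBr3 is applied before the acid-sensitive stilbene exists, and the electron-poor Cd aryl group prevents ionisation of the Cd–O bond, so that all four stereocentres should survive.

Step 17
Reactants: 25 core bromide pentaphenol tosylate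
Product: 27 core bromide hexaacetate (CaR/CcS/CbS/CdS), via hexaphenol 26 (not isolated)
Conditions: KOH, MeOH/H2O, 65 °C, argon; HCl to pH 4, extract, concentrate; then Ac2O, pyridine, DMAP (cat.), rt
Reagents that add atoms: acetic anhydride, CC(=O)OC(C)=O
Why: Alkaline hydrolysis of the aryl sulfonate on the robust bromide core followed by peracetylation exchanges all protecting groups for acetates, which tolerate the Heck coupling and are cleaved under neutral conditions at the end.

Step 18
Reactants: 12 1-bromo-3,5-dimethoxybenzene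
Product: 28 1-bromo-2-iodo-3,5-dimethoxybenzene
Conditions: N-iodosuccinimide, CF3CO2H (cat.), MeCN, rt
Reagents that add atoms: N-iodosuccinimide, O=C1CCC(=O)N1I
Why: Electrophilic aromatic iodination occurs ortho to one and para to the other methoxy group, next to bromine, because the position between the two methoxy groups is more hindered.

Step 19
Reactants: 28 1-bromo-2-iodo-3,5-dimethoxybenzene; 29 1-ethynyl-4-methoxybenzene
Product: 30 1-bromo-3,5-dimethoxy-2-[(4-methoxyphenyl)ethynyl]benzene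
Conditions: PdCl2(PPh3)2 (3 mol %), CuI (5 mol %), Et3N/THF, 50 °C
Reagents that add atoms: none
Why: Sonogashira coupling takes place at the carbon–iodine bond, which undergoes oxidative addition far faster than the neighbouring carbon–bromine bond.

Step 20
Reactants: 30 1-bromo-3,5-dimethoxy-2-[(4-methoxyphenyl)ethynyl]benzene
Product: 31 4-bromo-3-iodo-6-methoxy-2-(4-methoxyphenyl)benzofuran
Conditions: I2 (1.5 equiv), CH2Cl2, rt
Reagents that add atoms: iodine, II
Why: Electrophilic iodocyclisation of the 2-alkynylanisole (5-endo-dig attack of the methoxy oxygen on the iodonium-activated alkyne, then demethylation by iodide) builds the benzofuran and leaves iodine at C3 for the next coupling.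

Step 21
Reactants: 31 4-bromo-3-iodo-6-methoxy-2-(4-methoxyphenyl)benzofuran; 32 3,5-dimethoxyphenylboronic acid
Product: 33 4-bromo-3-(3,5-dimethoxyphenyl)-6-methoxy-2-(4-methoxyphenyl)benzofuran
Conditions: Pd(PPh3)4 (5 mol %), Na2CO3, 1,4-dioxane/H2O, 80 °C
Reagents that add atoms: none
Why: Suzuki–Miyaura coupling is again selective for iodide over bromide and installs the 3,5-dimethoxyphenyl group at C3.

Step 22
Reactants: 33 4-bromo-3-(3,5-dimethoxyphenyl)-6-methoxy-2-(4-methoxyphenyl)benzofuran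
Product: 35 2-(4-acetoxyphenyl)-4-bromo-3-(3,5-diacetoxyphenyl)benzofuran-6-yl acetate, via tetraphenol 34 (not isolated)
Conditions: BBr3 (8 equiv), CH2Cl2, −78 °C to rt; H2O, extract, concentrate; then Ac2O, pyridine, rt
Reagents that add atoms: acetic anhydride, CC(=O)OC(C)=O
Why: The fully aromatic benzofuran tolerates BBr3 demethylation, and acetylation of the crude tetraphenol brings this fragment to the same protecting-group scheme as 27.

Step 23
Reactants: 35 2-(4-acetoxyphenyl)-4-bromo-3-(3,5-diacetoxyphenyl)benzofuran-6-yl acetate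
Product: 36 2-(4-acetoxyphenyl)-3-(3,5-diacetoxyphenyl)-4-ethenylbenzofuran-6-yl acetate
Conditions: Bu3SnCH=CH2, Pd(PPh3)4 (5 mol %), BHT (trace), toluene, 100 °C
Reagents that add atoms: tributyl(vinyl)stannane, C=C[Sn](CCCC)(CCCC)CCCC
Why: Stille vinylation proceeds under neutral, base-free conditions that spare the aryl acetates and converts the C4 bromide into the styrene needed for the union.

Step 24
Reactants: 27 core bromide hexaacetate; 36 2-(4-acetoxyphenyl)-3-(3,5-diacetoxyphenyl)-4-ethenylbenzofuran-6-yl acetate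
Product: 37 decaacetate of the target ((E)-stilbene; CaR/CcS/CbS/CdS)
Conditions: Pd(OAc)2 (10 mol %), P(o-tol)3 (20 mol %), Et3N, DMF, 95 °C
Reagents that add atoms: none
Why: Mizoroki–Heck arylation of the terminal alkene carbon by the unhindered aryl bromide followed by syn β-hydride elimination gives the (E)-stilbene and joins both halves without touching the stereocentres.

Step 25
Reactants: 37 decaacetate of the target
Product: 38 CNP0339094.1 (target)
Conditions: NH4OAc (excess), MeOH (5% H2O), degassed, rt to 40 °C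
Reagents that add atoms: none
Why: NH4OAc-promoted methanolysis of aryl acetates is a neutral transesterification, so neither the acid-sensitive stilbene next to a resorcinol ring nor oxidation-prone phenolates are put at risk while the ten phenols are released.

Compound list
1 | 1-(2,6-dihydroxy-4-methoxyphenyl)ethan-1-one | CC(=O)c1c(O)cc(OC)cc1O | starting material
2 | 1-[2-(benzyloxy)-6-hydroxy-4-methoxyphenyl]ethan-1-one | CC(=O)c1c(O)cc(OC)cc1OCc1ccccc1 | intermediate
3 | (E)-1-[2-(benzyloxy)-6-hydroxy-4-methoxyphenyl]-3-(dimethylamino)prop-2-en-1-one | CN(C)/C=C/C(=O)c1c(O)cc(OC)cc1OCc1ccccc1 | intermediate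
4 | 5-(benzyloxy)-7-methoxy-4H-chromen-4-one | COc1cc(OCc2ccccc2)c2C(=O)C=COc2c1 | intermediate
5 | 4-hydroxyphenylboronic acid | OB(O)c1ccc(O)cc1 | starting material
6 | 4-(tosyloxy)phenylboronic acid | Cc1ccc(cc1)S(=O)(=O)Oc1ccc(cc1)B(O)O | intermediate
7 | (2S)-5-(benzyloxy)-7-methoxy-2-[4-(tosyloxy)phenyl]chroman-4-one | COc1cc(OCc2ccccc2)c2C(=O)C[C@@H](c3ccc(OS(=O)(=O)c4ccc(C)cc4)cc3)Oc2c1 | intermediate
8 | (2S)-5-(benzyloxy)-4,7-dimethoxy-2-[4-(tosyloxy)phenyl]-2H-chromene | COc1cc(OCc2ccccc2)c2C(OC)=C[C@@H](c3ccc(OS(=O)(=O)c4ccc(C)cc4)cc3)Oc2c1 | intermediate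
9 | 2,3-trans-3-[acetoxy(phenyl)-λ3-iodanyl]-5-(benzyloxy)-4,4,7-trimethoxy-2-[4-(tosyloxy)phenyl]chromane (C2 arranged as in 7) | COc1cc(OCc2ccccc2)c2C(OC)(OC)[C@H](I(OC(C)=O)c3ccccc3)[C@@H](c3ccc(OS(=O)(=O)c4ccc(C)cc4)cc3)Oc2c1 | intermediate
10 | methyl (2S,3S)-4-(benzyloxy)-6-methoxy-2-[4-(tosyloxy)phenyl]-2,3-dihydrobenzofuran-3-carboxylate (trans) | COc1cc(OCc2ccccc2)c2c(c1)O[C@H](c1ccc(OS(=O)(=O)c3ccc(C)cc3)cc1)[C@H]2C(=O)OC | intermediate
11 | (2S,3S)-4-(benzyloxy)-6-methoxy-2-[4-(tosyloxy)phenyl]-2,3-dihydrobenzofuran-3-carboxylic acid | COc1cc(OCc2ccccc2)c2c(c1)O[C@H](c1ccc(OS(=O)(=O)c3ccc(C)cc3)cc1)[C@H]2C(=O)O | intermediate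
12 | 1-bromo-3,5-dimethoxybenzene | COc1cc(Br)cc(OC)c1 | starting material
13 | (2S,3S)-4-(benzyloxy)-3-(3,5-dimethoxyphenyl)-6-methoxy-2-[4-(tosyloxy)phenyl]-2,3-dihydrobenzofuran | COc1cc(OCc2ccccc2)c2c(c1)O[C@H](c1ccc(OS(=O)(=O)c3ccc(C)cc3)cc1)[C@H]2c1cc(OC)cc(OC)c1 | intermediate
14 | (2S,3S)-3-(3,5-dimethoxyphenyl)-6-methoxy-2-[4-(tosyloxy)phenyl]-2,3-dihydrobenzofuran-4-ol | COc1cc(O)c2c(c1)O[C@H](c1ccc(OS(=O)(=O)c3ccc(C)cc3)cc1)[C@H]2c1cc(OC)cc(OC)c1 | intermediate
15 | (2S,3S)-3-(3,5-dimethoxyphenyl)-6-methoxy-2-[4-(tosyloxy)phenyl]-2,3-dihydrobenzofuran-4-yl trifluoromethanesulfonate | COc1cc(OS(=O)(=O)C(F)(F)F)c2c(c1)O[C@H](c1ccc(OS(=O)(=O)c3ccc(C)cc3)cc1)[C@H]2c1cc(OC)cc(OC)c1 | intermediate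
16 | (2S,3S)-3-(3,5-dimethoxyphenyl)-6-methoxy-2-[4-(tosyloxy)phenyl]-2,3-dihydrobenzofuran-4-carbaldehyde | COc1cc(C=O)c2c(c1)O[C@H](c1ccc(OS(=O)(=O)c3ccc(C)cc3)cc1)[C@H]2c1cc(OC)cc(OC)c1 | intermediate
17 | (2S,3S)-3-(3,5-dimethoxyphenyl)-6-methoxy-4-[(E)-2-nitroethenyl]-2-[4-(tosyloxy)phenyl]-2,3-dihydrobenzofuran | COc1cc(/C=C/[N+](=O)[O-])c2c(c1)O[C@H](c1ccc(OS(=O)(=O)c3ccc(C)cc3)cc1)[C@H]2c1cc(OC)cc(OC)c1 | intermediate
18 | 5-bromo-2-methoxyphenylboronic acid | COc1ccc(Br)cc1B(O)O | starting material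
19 | (2S,3S)-4-[(1R)-1-(5-bromo-2-methoxyphenyl)-2-nitroethyl]-3-(3,5-dimethoxyphenyl)-6-methoxy-2-[4-(tosyloxy)phenyl]-2,3-dihydrobenzofuran | COc1cc([C@@H](C[N+](=O)[O-])c3cc(Br)ccc3OC)c2c(c1)O[C@H](c1ccc(OS(=O)(=O)c3ccc(C)cc3)cc1)[C@H]2c1cc(OC)cc(OC)c1 | intermediate
20 | sodium nitronate of 19 | COc1cc([C@@H](C=[N+]([O-])[O-])c3cc(Br)ccc3OC)c2c(c1)O[C@H](c1ccc(OS(=O)(=O)c3ccc(C)cc3)cc1)[C@H]2c1cc(OC)cc(OC)c1.[Na+] | intermediate
21 | (2R)-2-(5-bromo-2-methoxyphenyl)-2-{(2S,3S)-3-(3,5-dimethoxyphenyl)-6-methoxy-2-[4-(tosyloxy)phenyl]-2,3-dihydrobenzofuran-4-yl}acetaldehyde | COc1cc([C@@H](C=O)c3cc(Br)ccc3OC)c2c(c1)O[C@H](c1ccc(OS(=O)(=O)c3ccc(C)cc3)cc1)[C@H]2c1cc(OC)cc(OC)c1 | intermediate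
22 | 4-methoxyphenylmagnesium bromide | COc1ccc([Mg]Br)cc1 | starting material
23 | (2R)-2-(5-bromo-2-methoxyphenyl)-2-{(2S,3S)-3-(3,5-dimethoxyphenyl)-6-methoxy-2-[4-(tosyloxy)phenyl]-2,3-dihydrobenzofuran-4-yl}-1-(4-methoxyphenyl)ethan-1-ol (carbinol epimers) | COc1cc([C@@H](C(O)c3ccc(OC)cc3)c3cc(Br)ccc3OC)c2c(c1)O[C@H](c1ccc(OS(=O)(=O)c3ccc(C)cc3)cc1)[C@H]2c1cc(OC)cc(OC)c1 | intermediate
24 | core bromide, pentamethyl ether tosylate (CaR/CcS/CbS/CdS) | COc1ccc(Br)cc1[C@H]2c3cc(OC)cc4c3[C@H](c3cc(OC)cc(OC)c3[C@@H]2c2ccc(OC)cc2)[C@@H](c2ccc(OS(=O)(=O)c3ccc(C)cc3)cc2)O4 | intermediate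
25 | core bromide, pentaphenol tosylate (CaR/CcS/CbS/CdS) | Oc1ccc(Br)cc1[C@H]2c3cc(O)cc4c3[C@H](c3cc(O)cc(O)c3[C@@H]2c2ccc(O)cc2)[C@@H](c2ccc(OS(=O)(=O)c3ccc(C)cc3)cc2)O4 | intermediate
26 | core bromide, hexaphenol (CaR/CcS/CbS/CdS) | Oc1ccc(Br)cc1[C@H]2c3cc(O)cc4c3[C@H](c3cc(O)cc(O)c3[C@@H]2c2ccc(O)cc2)[C@@H](c2ccc(O)cc2)O4 | intermediate
27 | core bromide, hexaacetate (CaR/CcS/CbS/CdS) | CC(=O)Oc1ccc(Br)cc1[C@H]2c3cc(OC(C)=O)cc4c3[C@H](c3cc(OC(C)=O)cc(OC(C)=O)c3[C@@H]2c2ccc(OC(C)=O)cc2)[C@@H](c2ccc(OC(C)=O)cc2)O4 | intermediate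
28 | 1-bromo-2-iodo-3,5-dimethoxybenzene | COc1cc(Br)c(I)c(OC)c1 | intermediate
29 | 1-ethynyl-4-methoxybenzene | C#Cc1ccc(OC)cc1 | starting material
30 | 1-bromo-3,5-dimethoxy-2-[(4-methoxyphenyl)ethynyl]benzene | COc1cc(Br)c(C#Cc2ccc(OC)cc2)c(OC)c1 | intermediate
31 | 4-bromo-3-iodo-6-methoxy-2-(4-methoxyphenyl)benzofuran | COc1cc(Br)c2c(I)c(-c3ccc(OC)cc3)oc2c1 | intermediate
32 | 3,5-dimethoxyphenylboronic acid | COc1cc(cc(OC)c1)B(O)O | starting material
33 | 4-bromo-3-(3,5-dimethoxyphenyl)-6-methoxy-2-(4-methoxyphenyl)benzofuran | COc1cc(Br)c2c(-c3cc(OC)cc(OC)c3)c(-c3ccc(OC)cc3)oc2c1 | intermediate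
34 | 5-[4-bromo-6-hydroxy-2-(4-hydroxyphenyl)benzofuran-3-yl]benzene-1,3-diol | Oc1cc(Br)c2c(-c3cc(O)cc(O)c3)c(-c3ccc(O)cc3)oc2c1 | intermediate
35 | 2-(4-acetoxyphenyl)-4-bromo-3-(3,5-diacetoxyphenyl)benzofuran-6-yl acetate | CC(=O)Oc1cc(Br)c2c(-c3cc(OC(C)=O)cc(OC(C)=O)c3)c(-c3ccc(OC(C)=O)cc3)oc2c1 | intermediate
36 | 2-(4-acetoxyphenyl)-3-(3,5-diacetoxyphenyl)-4-ethenylbenzofuran-6-yl acetate | C=Cc1cc(OC(C)=O)cc2oc(-c3ccc(OC(C)=O)cc3)c(-c3cc(OC(C)=O)cc(OC(C)=O)c3)c12 | intermediate
37 | decaacetate of the target ((E); CaR/CcS/CbS/CdS) | CC(=O)Oc1ccc(-c2oc3cc(OC(C)=O)cc(/C=C/c4ccc(OC(C)=O)c([C@H]5c6cc(OC(C)=O)cc7c6[C@H](c6cc(OC(C)=O)cc(OC(C)=O)c6[C@@H]5c5ccc(OC(C)=O)cc5)[C@@H](c5ccc(OC(C)=O)cc5)O7)c4)c3c2-c2cc(OC(C)=O)cc(OC(C)=O)c2)cc1 | intermediate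
38 | CNP0339094.1 ((E); CaR/CcS/CbS/CdS) | Oc1ccc(-c2oc3cc(O)cc(/C=C/c4ccc(O)c([C@H]5c6cc(O)cc7c6[C@H](c6cc(O)cc(O)c6[C@@H]5c5ccc(O)cc5)[C@@H](c5ccc(O)cc5)O7)c4)c3c2-c2cc(O)cc(O)c2)cc1 | target

Total step count: 25
Longest linear sequence: 18 steps (1, 2, 4–17, 24, 25)

Steps most likely to fail

**Step 5.** The oxidation may be diverted by migration of the 2-aryl group, by dehydrogenation of the heterocycle or by electrophilic attack of the oxidant on ring A. The acid may also erode the C2 configuration through reversible ring opening. The fallback sets out from 7 and comes back at 10, and it makes the same C3–C4a bond by a Wolff ring contraction instead of an oxidation. Flavanone 7 is C-acylated at −78 °C (LiN(SiMe3)2, CF3CO2CH2CF3) to the 3-trifluoroacetyl flavanone F1. Detrifluoroacetylative diazo transfer (MsN3, Et3N, moist MeCN) gives the 3-diazoflavanone F2. Irradiation (365 nm) in methanol then expels nitrogen, shifts C4a to C3 and traps the ketene as ester 10 together with the cis ester F3, which catalytic DBU equilibrates to 10.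

**Step 7.** Capture of the hindered benzylic radical by nickel may be too slow, so that radical dimerisation, hydrogen abstraction or simple protodecarboxylation takes over. The fallback sets out from 11 and comes back at 13, and it replaces light-driven oxidative activation and the aryl halide by thermal reductive activation and an aryl nucleophile. Acid 11 is esterified with N-hydroxytetrachlorophthalimide (diisopropylcarbodiimide, DMAP cat.) to the redox-active ester F4. This ester is coupled with boronic acid 32 in a decarboxylative Suzuki-type arylation (NiCl2·6H2O, 4,7-diphenyl-1,10-phenanthroline, Et3N, 1,4-dioxane/DMF, 75 °C), again trans by approach anti to the C2 aryl group.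

**Step 13.** Enolisation of the diarylacetaldehyde during the Nef reaction, the work-up or the following addition may erode the Ca configuration, and the reduction may stall before hydrolysis. The fallback sets out from 19 and comes back at 24. It never passes through an aldehyde, closes the ring by acylation and brings in the anisyl group last.
- Nitroalkane 19 is oxidised (NaNO2, AcOH, DMSO, 35 °C) to the diarylacetic acid F5.
- Intramolecular Friedel–Crafts acylation of ring B ((CF3CO)2O, CF3CO2H, CH2Cl2, 0 °C) gives the seven-membered ketone F6.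
- Luche reduction (NaBH4, CeCl3·7H2O, MeOH/THF, −20 °C) gives the benzylic alcohol F7.
- Bi(OTf)3-catalysed Friedel–Crafts alkylation of excess anisole by the dimethoxyaryl-stabilised Cc cation of F7, with para attack from the open convex face anti to ring S, delivers 24.

Further compounds
F1 | step 5 | (2S)-5-(benzyloxy)-7-methoxy-2-[4-(tosyloxy)phenyl]-3-(trifluoroacetyl)chroman-4-one (C3 undefined) | COc1cc(OCc2ccccc2)c2C(=O)C(C(=O)C(F)(F)F)[C@@H](c3ccc(OS(=O)(=O)c4ccc(C)cc4)cc3)Oc2c1
F2 | step 5 | 5-(benzyloxy)-3-diazo-7-methoxy-2-[4-(tosyloxy)phenyl]chroman-4-one (C2 arranged as in 7, descriptor R) | COc1cc(OCc2ccccc2)c2C(=O)C(=[N+]=[N-])[C@@H](c3ccc(OS(=O)(=O)c4ccc(C)cc4)cc3)Oc2c1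
F3 | step 5 | methyl (2S,3R)-4-(benzyloxy)-6-methoxy-2-[4-(tosyloxy)phenyl]-2,3-dihydrobenzofuran-3-carboxylate (cis) | COc1cc(OCc2ccccc2)c2c(c1)O[C@H](c1ccc(OS(=O)(=O)c3ccc(C)cc3)cc1)[C@@H]2C(=O)OC
F4 | step 7 | 4,5,6,7-tetrachloro-1,3-dioxoisoindolin-2-yl (2S,3S)-4-(benzyloxy)-6-methoxy-2-[4-(tosyloxy)phenyl]-2,3-dihydrobenzofuran-3-carboxylate | COc1cc(OCc2ccccc2)c2c(c1)O[C@H](c1ccc(OS(=O)(=O)c3ccc(C)cc3)cc1)[C@H]2C(=O)ON1C(=O)c2c(Cl)c(Cl)c(Cl)c(Cl)c2C1=O
F5 | step 13 | (2R)-2-(5-bromo-2-methoxyphenyl)-2-{(2S,3S)-3-(3,5-dimethoxyphenyl)-6-methoxy-2-[4-(tosyloxy)phenyl]-2,3-dihydrobenzofuran-4-yl}acetic acid | COc1cc([C@@H](C(=O)O)c3cc(Br)ccc3OC)c2c(c1)O[C@H](c1ccc(OS(=O)(=O)c3ccc(C)cc3)cc1)[C@H]2c1cc(OC)cc(OC)c1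
F6 | step 13 | seven-membered ketone (C=O at Cc; Ca, Cb, Cd as in 24) | COc1ccc(Br)cc1[C@H]2c3cc(OC)cc4c3[C@H](c3cc(OC)cc(OC)c3C2=O)[C@@H](c2ccc(OS(=O)(=O)c3ccc(C)cc3)cc2)O4
F7 | step 13 | seven-membered benzylic alcohol (OH at Cc, undefined; Ca, Cb, Cd as in 24) | COc1ccc(Br)cc1[C@H]2c3cc(OC)cc4c3[C@H](c3cc(OC)cc(OC)c3C2O)[C@@H](c2ccc(OS(=O)(=O)c3ccc(C)cc3)cc2)O4
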